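A direct plan would close ring C last: 1,5-dibromo-2,3,4-trimethoxybenzene (A1) would be hydroxylated twice to 4,5,6-trimethoxyresorcinol (A2). A2 would be fused near 240 °C with the α-methoxy β-keto ester A3 (from a benzyl-protected 2,4-dihydroxybenzoate by crossed Claisen condensation) to the dibenzyl flavone A4, which would be hydrogenolysed.
- The thermal pyrone annulation of A2 with A3 would be weak: a labile keto ester and an air-sensitive penta-oxygenated phenol must survive a melt while C-acylation occurs at the one crowded ring carbon; decarboxylation, retro-Claisen cleavage and tar would compete.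
- The double palladium-catalysed hydroxylation of A1 to A2 would be weak: it only exchanges Br for OH on a ready-made ring, hydrodebromination competes, and A2 oxidises readily to quinones.
- The crossed Claisen condensation to A3 would be weak: an electron-rich, ortho-substituted benzoate is a poor electrophile, so self-condensation of the methoxyacetate enolate competes.

Retrosynthetic overview
- Ring A, with its contiguous 5-OH, 6-OMe, 7-OMe, 8-OMe array, is cut back to dimethyl squarate: C6 and C7 with their methoxy groups are the squarate alkene, C5 and C8 its two carbonyl carbons.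
- C8–C8a forms by addition of a C6-lithiated 2-aryl-3-methoxy-4-pyranone (ring C with ring B attached) to the squarate. C4a–C5 forms in a thermal four-electron ring opening and six-electron ring closure, and tautomerisation gives the 5-OH phenol.
- Ring order: B (bought), then C (bought pyranone, arylated at C2), then A last, the reverse of the direct plan.
- No penta-oxygenated resorcinol, no melt and no Claisen condensation are needed; methylating the carbinol oxygen before ring expansion sets the 8-OMe/5-OH distinction.

Key step: step 6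

Remark: C6–H of the 4-pyranone (next to the ring oxygen) is assumed to be the kinetic site of deprotonation by a hindered lithium amide, as for C2–H of chromones and C6–H of uracils.

Step 1
Reactants: 1 3-hydroxy-4H-pyran-4-one (pyromeconic acid)
Product: 2 2-bromo-3-hydroxy-4H-pyran-4-one
Conditions: NBS (1.05 equiv), MeCN, 0 °C to rt, dark
Reagents that add atoms: N-bromosuccinimide, O=C1CCC(=O)N1Br
Why: Electrophilic bromination of the enolic 3-hydroxypyranone at C2, the enol β-carbon ortho to the OH and next to the ring oxygen, the same site at which kojic and pyromeconic acid take up electrophiles.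

Step 2
Reactants: 2 2-bromo-3-hydroxy-4H-pyran-4-one
Product: 3 2-bromo-3-methoxy-4H-pyran-4-one
Conditions: MeI (1.5 equiv), K2CO3 (1.5 equiv), acetone, 40 °C
Reagents that add atoms: iodomethane, CI
Why: Williamson O-methylation of the acidic enolic 3-OH, in which carbonate is too weak a nucleophile to displace the vinylogous acyl bromide at C2.

Step 3
Reactants: 4 4-bromobenzene-1,3-diol (4-bromoresorcinol)
Product: 5 1-bromo-2,4-bis(methoxymethoxy)benzene
Conditions: MOMCl (2.6 equiv), iPr2NEt (3 equiv), CH2Cl2, 0 °C to rt
Reagents that add atoms: chloromethyl methyl ether, COCCl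
Why: Double O-alkylation of the two phenols with the α-chloro ether (acetal protection), giving ethers that are inert to organolithium, organozinc and hot toluene and are removed by dilute acid at the end.

Step 4
Reactants: 5 1-bromo-2,4-bis(methoxymethoxy)benzene; 3 2-bromo-3-methoxy-4H-pyran-4-one
Product: 8 2-[2,4-bis(methoxymethoxy)phenyl]-3-methoxy-4H-pyran-4-one, via aryllithium 6 (not isolated), via arylzinc chloride 7 (not isolated)
Conditions: 5 (1.2 equiv), nBuLi (1.2 equiv), THF, −78 °C; ZnCl2 (1.3 equiv), −78 °C to rt; then 3 (1.0 equiv), Pd(OAc)2 (2 mol %), SPhos (4 mol %), THF, 50 °C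
Reagents that add atoms: none
Why: Bromine–lithium exchange (faster than ortho-lithiation, the aryllithium being chelated by the ortho acetal), transmetalation to zinc and Negishi cross-coupling, in which zerovalent palladium inserts easily into the C2–Br bond of the vinylogous acyl bromide 3 and the arylzinc leaves the pyranone carbonyl untouched.

Step 5
Reactants: 8 2-[2,4-bis(methoxymethoxy)phenyl]-3-methoxy-4H-pyran-4-one; 9 3,4-dimethoxycyclobut-3-ene-1,2-dione (dimethyl squarate)
Product: 12 4-{6-[2,4-bis(methoxymethoxy)phenyl]-5-methoxy-4-oxo-4H-pyran-2-yl}-2,3,4-trimethoxycyclobut-2-en-1-one (racemic), via 6-lithiopyranone 10 (not isolated), via lithium alkoxide 11 (not isolated)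
Conditions: 2,2,6,6-tetramethylpiperidine (1.2 equiv), nBuLi (1.15 equiv), THF, −78 °C; 8, −78 °C, 20 min; cannulate into 9 (1.3 equiv), THF, −78 °C; MeOTf (1.2 equiv), −78 to −20 °C; aq. NaHCO3, chromatography on Et3N-deactivated silica
Reagents that add atoms: methyl trifluoromethanesulfonate, COS(=O)(=O)C(F)(F)F
Why: Kinetic deprotonation of the only C–H next to the ring oxygen (pyranone C6) by the hindered lithium amide, 1,2-addition of the resulting alkenyllithium to one of the two equivalent squarate carbonyls (mono-addition at −78 °C) and O-methylation of the tertiary lithium alkoxide in the flask, in which the new quaternary carbon is racemic and later becomes sp2 C8.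

Step 6
Reactants: 12 4-{6-[2,4-bis(methoxymethoxy)phenyl]-5-methoxy-4-oxo-4H-pyran-2-yl}-2,3,4-trimethoxycyclobut-2-en-1-one
Product: 15 2-[2,4-bis(methoxymethoxy)phenyl]-5-hydroxy-3,6,7,8-tetramethoxy-4H-chromen-4-one, via dienylketene 13 (not isolated), via 4a-H dienone 14 (not isolated)
Conditions: degassed toluene (0.02 M), 110 °C, Ar (p-xylene, 138 °C, if ring opening is slow)
Reagents that add atoms: none
Why: Moore rearrangement of a 4-alkenyl-4-alkoxycyclobutenone: conrotatory four-electron opening of the C1–C4 bond gives dienylketene 13, in which the donor 4-OMe rotates outward and the pyranonyl group inward, so the ketene carbon and pyranone C5 end up cis. Ring A then closes by a disrotatory six-electron electrocyclisation that joins the electrophilic ketene carbon to the nucleophilic enol-ether β-carbon C5 of the pyranone, giving the 4a-H dienone 14. Enolisation of 14 aromatises ring A, driven by aromaticity and by the 5-OH to C4=O hydrogen bond. The closest precedents are the thermal conversions of 4-aryl-, 4-furyl- and 4-alkenyl-4-methoxycyclobutenones into 4-methoxy-1-naphthols, benzofuranols and phenols. Regiochemistry is fixed by connectivity: the ketene can reach only C5 of the pyranone, the methylated carbinol carbon becomes C8 (8-OMe), the ketene carbon becomes C5 (5-OH) and the squarate methoxy groups become 6- and 7-OMe. Ring opening with the methoxy group inward is reversible and unproductive, and no stereocentre survives.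

Step 7
Reactants: 15 2-[2,4-bis(methoxymethoxy)phenyl]-5-hydroxy-3,6,7,8-tetramethoxy-4H-chromen-4-one
Product: 16 5,2',4'-trihydroxy-3,6,7,8-tetramethoxyflavone
Conditions: 3 M aq. HCl (5 equiv), MeOH/THF 3:1, 45 °C
Reagents that add atoms: none
Why: Acid-catalysed cleavage of the two methoxymethyl acetals via oxocarbenium ions that methanol traps as dimethoxymethane, under which the four aryl and enol methyl ethers and the flavone core are inert and the achiral target results.

Compound list
1 | 3-hydroxy-4H-pyran-4-one (pyromeconic acid) | O=c1ccocc1O | starting material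
2 | 2-bromo-3-hydroxy-4H-pyran-4-one | O=c1ccoc(Br)c1O | intermediate
3 | 2-bromo-3-methoxy-4H-pyran-4-one | COc1c(Br)occc1=O | intermediate
4 | 4-bromobenzene-1,3-diol (4-bromoresorcinol) | Oc1ccc(Br)c(O)c1 | starting material
5 | 1-bromo-2,4-bis(methoxymethoxy)benzene | COCOc1ccc(Br)c(OCOC)c1 | intermediate
6 | [2,4-bis(methoxymethoxy)phenyl]lithium (formed in situ) | [Li]c1ccc(OCOC)cc1OCOC | intermediate
7 | [2,4-bis(methoxymethoxy)phenyl]zinc chloride (formed in situ) | Cl[Zn]c1ccc(OCOC)cc1OCOC | intermediate
8 | 2-[2,4-bis(methoxymethoxy)phenyl]-3-methoxy-4H-pyran-4-one | COCOc1ccc(-c2occc(=O)c2OC)c(OCOC)c1 | intermediate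
9 | 3,4-dimethoxycyclobut-3-ene-1,2-dione (dimethyl squarate) | COC1=C(OC)C(=O)C1=O | starting material
10 | {6-[2,4-bis(methoxymethoxy)phenyl]-5-methoxy-4-oxo-4H-pyran-2-yl}lithium (formed in situ) | [Li]c1cc(=O)c(OC)c(-c2ccc(OCOC)cc2OCOC)o1 | intermediate
11 | lithium 1-{6-[2,4-bis(methoxymethoxy)phenyl]-5-methoxy-4-oxo-4H-pyran-2-yl}-2,3-dimethoxy-4-oxocyclobut-2-en-1-olate (racemic, formed in situ) | [Li+].[O-]C1(c2cc(=O)c(OC)c(-c3ccc(OCOC)cc3OCOC)o2)C(OC)=C(OC)C1=O | intermediate
12 | 4-{6-[2,4-bis(methoxymethoxy)phenyl]-5-methoxy-4-oxo-4H-pyran-2-yl}-2,3,4-trimethoxycyclobut-2-en-1-one (racemic) | COC1=C(OC)C(OC)(c2cc(=O)c(OC)c(-c3ccc(OCOC)cc3OCOC)o2)C1=O | intermediate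
13 | (Z)-4-{6-[2,4-bis(methoxymethoxy)phenyl]-5-methoxy-4-oxo-4H-pyran-2-yl}-2,3,4-trimethoxybuta-1,3-dien-1-one (dienylketene, formed in situ) | O=C=C(OC)/C(OC)=C(OC)\c1cc(=O)c(OC)c(-c2ccc(OCOC)cc2OCOC)o1 | intermediate
14 | 2-[2,4-bis(methoxymethoxy)phenyl]-3,6,7,8-tetramethoxy-4aH-chromene-4,5-dione (racemic, formed in situ) | COC1=C(OC)C(=O)C2C(=O)C(OC)=C(c3ccc(OCOC)cc3OCOC)OC2=C1OC | intermediate
15 | 2-[2,4-bis(methoxymethoxy)phenyl]-5-hydroxy-3,6,7,8-tetramethoxy-4H-chromen-4-one | COCOc1ccc(-c2oc3c(OC)c(OC)c(OC)c(O)c3c(=O)c2OC)c(OCOC)c1 | intermediate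
16 | 5,2',4'-trihydroxy-3,6,7,8-tetramethoxyflavone (achiral) | COc1c(OC)c(O)c2c(=O)c(OC)c(-c3ccc(O)cc3O)oc2c1OC | target

Total step count: 7. Longest linear sequence: 6 (steps 1, 2, 4, 5, 6, 7 from compound 1).

Steps most likely to fail

Step 5. The lithium amide may deprotonate elsewhere (pyranone C5, or ring B between the two acetal oxygens), the lithiated pyranone may add to unreacted 8, and excess MeOTf may O-methylate the pyranone carbonyl. The fallback sets out from 8 and comes back at 10. Zincation of 8 with TMPZnCl·LiCl (THF, 25 °C), a base that metalates chromones and 4-pyranones next to the ring oxygen and gives an organozinc that does not add to the substrate, should give the pyranonylzinc chloride F1. Iodinolysis (I2, THF, 0 °C) should give 2-[2,4-bis(methoxymethoxy)phenyl]-6-iodo-3-methoxy-4H-pyran-4-one F2. Iodine–lithium exchange on F2 (nBuLi, THF, −100 °C, faster than addition to the vinylogous ester) should then deliver 10 at that carbon only, and the addition to 9 and methylation proceed as written.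

Step 6. The crowded, fully oxygenated dienylketene may be captured intermolecularly (dimerisation, trace protic material) before ring closure, or the tertiary, doubly allylic methyl ether may ionise at 110 °C. The fallback sets out from 11 and comes back at 15. Alkoxide 11 is protonated (aq. NH4Cl, −78 °C) instead of methylated, to give 4-{6-[2,4-bis(methoxymethoxy)phenyl]-5-methoxy-4-oxo-4H-pyran-2-yl}-4-hydroxy-2,3-dimethoxycyclobut-2-en-1-one F3. Thermolysis of this free carbinol (degassed toluene, 110 °C, Ar) is the most widely used form of the rearrangement and should give the hydroquinone 2-[2,4-bis(methoxymethoxy)phenyl]-5,8-dihydroxy-3,6,7-trimethoxy-4H-chromen-4-one F4. The 8-OH, which is not hydrogen-bonded, is then methylated selectively over the chelated 5-OH (Me2SO4, 1.05 equiv, K2CO3, acetone, rt, Ar) to give 15. The 8-OMe/5-OH distinction then rests on chelation after ring formation, not on trapping the alkoxide before it.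

Step 4. Transmetalation of the ortho-chelated arylzinc may be slow, so that protodezincation of 7 and reduction or homocoupling of 3 take over. The fallback reverses the polarity of the coupling; it sets out from 1 (with 5) and comes back at 8. O-Methylation of 1 (MeI, K2CO3, acetone) should give 3-methoxy-4H-pyran-4-one F5. Zincation with TMPZnCl·LiCl at C2, the C–H flanked by the ring oxygen and the 3-methoxy group, should give (3-methoxy-4-oxo-4H-pyran-2-yl)zinc chloride F6. Negishi coupling of F6 with aryl bromide 5 (Pd(OAc)2, SPhos, THF, 50 °C) should give 8 without bromopyranone 3 or an aryllithium.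

Further compounds
F1 | step 5 | {6-[2,4-bis(methoxymethoxy)phenyl]-5-methoxy-4-oxo-4H-pyran-2-yl}zinc chloride | Cl[Zn]c1cc(=O)c(OC)c(-c2ccc(OCOC)cc2OCOC)o1
F2 | step 5 | 2-[2,4-bis(methoxymethoxy)phenyl]-6-iodo-3-methoxy-4H-pyran-4-one | COCOc1ccc(-c2oc(I)cc(=O)c2OC)c(OCOC)c1
F3 | step 6 | 4-{6-[2,4-bis(methoxymethoxy)phenyl]-5-methoxy-4-oxo-4H-pyran-2-yl}-4-hydroxy-2,3-dimethoxycyclobut-2-en-1-one (racemic) | COC1=C(OC)C(O)(c2cc(=O)c(OC)c(-c3ccc(OCOC)cc3OCOC)o2)C1=O
F4 | step 6 | 2-[2,4-bis(methoxymethoxy)phenyl]-5,8-dihydroxy-3,6,7-trimethoxy-4H-chromen-4-one | COCOc1ccc(-c2oc3c(O)c(OC)c(OC)c(O)c3c(=O)c2OC)c(OCOC)c1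
F5 | step 4 | 3-methoxy-4H-pyran-4-one | COc1coccc1=O
F6 | step 4 | (3-methoxy-4-oxo-4H-pyran-2-yl)zinc chloride | COc1c([Zn]Cl)occc1=O
A1 | direct plan | 1,5-dibromo-2,3,4-trimethoxybenzene | COc1c(Br)cc(Br)c(OC)c1OC
A2 | direct plan | 4,5,6-trimethoxybenzene-1,3-diol | COc1c(O)cc(O)c(OC)c1OC
A3 | direct plan | methyl 3-[2,4-bis(benzyloxy)phenyl]-2-methoxy-3-oxopropanoate | COC(=O)C(OC)C(=O)c1ccc(OCc2ccccc2)cc1OCc1ccccc1
A4 | direct plan | 2-[2,4-bis(benzyloxy)phenyl]-5-hydroxy-3,6,7,8-tetramethoxy-4H-chromen-4-one | COc1c(OC)c(O)c2c(=O)c(OC)c(-c3ccc(OCc4ccccc4)cc3OCc3ccccc3)oc2c1OC
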